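**Retrosynthetic overview** (carotenoid numbering)
1. The array C8(=O)–C9(=C10H–C11)–C19H2–O-acyl, next to the unconjugated β-ring unit C5=C6–C7H2, is read as an allylically transposed Morita–Baylis–Hillman (MBH) adduct. The skeleton is therefore cut at C9–C10 inside the chromophore, not at a polyene C=C.
2. 25 ⇐ 24 (desilylation) ⇐ carbinol 21 + (E)-2-decenoic acid 22 by SN2′ Mitsunobu reaction. This makes C19–O, removes C10–O, sets (9E)-C9=C10 and erases the stereorandom C10.
3. 21 ⇐ C13 ynone 18 + C27 heptaenal 11 by hydroalumination/allenolate aldol (reductive MBH), forming C9–C10.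
4. 18 ⇐ carbonyl-ene reaction of methylenecyclohexane 14 (from (4R,6R)-actinol, C3 bought), which forms C7–C8 and C5=C6 in one event. 11 ⇐ Wittig reaction (C11′=C12′) of C15 salt 5 with C12 nitrile-aldehyde 7. 5 comes from (R)-α-ionone (C6′ bought, C3′ relayed by trans-selective P450 hydroxylation).
5. No ring is formed. Both six-membered rings are bought intact.

Key step: step 13

Assumption: (R)-α-ionone, (4R,6R)-actinol, 2,7-dimethylocta-2,4,6-trienedial, 3-(trimethylsilyl)propynal and (E)-2-decenoic acid are taken as catalogue compounds. All polyene steps are run under argon in dim light.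

**Step 1**
Reactants: 1 (R)-α-ionone
Product: 2 (3R,6R)-3-hydroxy-α-ionone = (E)-4-[(1R,4R)-4-hydroxy-2,6,6-trimethylcyclohex-2-en-1-yl]but-3-en-2-one
Conditions: α-ionone-hydroxylating P450 (with its redox partners, cell lysate) chosen from a panel for (3R,6R)-2, NADH (cat.), glucose dehydrogenase, D-glucose, air, Tris buffer pH 7.4, 30 °C
Reagents that add atoms: dioxygen, O=O
Why: Cytochrome P450 allylic C–H hydroxylation (hydrogen abstraction/oxygen rebound), documented for α-ionone itself, should oxidise only the ring allylic CH2 (C3′) and deliver oxygen to the face opposite the C6′ side chain, so the bought (6′R) centre is translated into the trans-(3′R,6′R) pair.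

**Step 2**
Reactants: 2 (3R,6R)-3-hydroxy-α-ionone
Product: 3 (3R,6R)-3-(tert-butyldimethylsilyloxy)-α-ionone
Conditions: TBSCl, imidazole, DMF, rt
Reagents that add atoms: tert-butyldimethylsilyl chloride, CC(C)(C)[Si](C)(C)Cl
Why: Standard silyl ether formation masks the allylic alcohol until the last step under conditions too mild to move the C4′=C5′ bond into conjugation.

**Step 3**
Reactants: 3 silyloxy-α-ionone
Product: 4 (1E)-1-[(1R,4R)-4-(tert-butyldimethylsilyloxy)-2,6,6-trimethylcyclohex-2-en-1-yl]-3-methylpenta-1,4-dien-3-ol (C9′ epimers)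
Conditions: vinylmagnesium bromide, THF, −78 → 0 °C
Reagents that add atoms: vinylmagnesium bromide, C=C[Mg]Br
Why: Grignard 1,2-addition to the enone carbonyl gives the vinyl carbinol, whose new C9′ centre forms as a mixture and is erased in step 4.

**Step 4**
Reactants: 4 vinyl carbinol
Product: 5 [(2E,4E)-5-[(1R,4R)-4-(tert-butyldimethylsilyloxy)-2,6,6-trimethylcyclohex-2-en-1-yl]-3-methylpenta-2,4-dien-1-yl]triphenylphosphonium bromide
Conditions: PPh3·HBr (1.0 equiv), CH2Cl2, 0 °C → rt; precipitation from Et2O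
Reagents that add atoms: triphenylphosphine hydrobromide, Br.c1ccc(cc1)P(c1ccccc1)c1ccccc1
Why: In this SN1′ phosphonium salt formation the tertiary bis-allylic alcohol ionises far more easily than the secondary allylic silyl ether, and PPh3 captures the pentadienyl cation at the primary C11′ terminus to give the (9′E) salt.

**Step 5**
Reactants: 6 (2E,4E,6E)-2,7-dimethylocta-2,4,6-trienedial (C10 dialdehyde)
Product: 7 (2E,4E,6E,8E)-4,9-dimethyl-10-oxodeca-2,4,6,8-tetraenenitrile
Conditions: (EtO)2P(O)CH2CN, NaH, THF, 0 °C; anion added slowly to 6 (3 equiv), −20 °C → rt; excess 6 recovered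
Reagents that add atoms: diethyl cyanomethylphosphonate, CCOP(=O)(CC#N)OCC
Why: E-selective Horner–Wadsworth–Emmons olefination adds C10–C11, and the excess of the symmetrical dialdehyde restricts the reaction to one end.

**Step 6**
Reactants: 5 C15 phosphonium bromide; 7 C12 nitrile-aldehyde
Product: 9 (2E,4E,6E,8E,10E,12E,14E)-15-[(1R,4R)-4-(tert-butyldimethylsilyloxy)-2,6,6-trimethylcyclohex-2-en-1-yl]-4,9,13-trimethylpentadeca-2,4,6,8,10,12,14-heptaenenitrile, via C15 ylide 8 (not isolated)
Conditions: NaHMDS (0.95 equiv), THF, −78 °C; then 7, −78 → 0 °C; crude product equilibrated with I2 (cat.), CH2Cl2, diffuse light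
Reagents that add atoms: none
Why: Wittig olefination with the semi-stabilised allylic ylide forms C11′=C12′, iodine-catalysed equilibration funnels the E/Z mixture to the all-E polyene, and the slight deficit of base protects the doubly allylic C6′–H.

**Step 7**
Reactants: 9 C27 nitrile
Product: 11 (2E,4E,6E,8E,10E,12E,14E)-15-[(1R,4R)-4-(tert-butyldimethylsilyloxy)-2,6,6-trimethylcyclohex-2-en-1-yl]-4,9,13-trimethylpentadeca-2,4,6,8,10,12,14-heptaenal (CHO = C10), via aluminium aldimine 10 (not isolated)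
Conditions: DIBAL-H (1.1 equiv), CH2Cl2, −78 °C; then wet silica gel, 0 °C
Reagents that add atoms: water, O
Why: Partial hydride reduction of a conjugated nitrile stops at the N-aluminio aldimine, which neutral hydrolysis converts to the polyenal without touching the silyl ether.

**Step 8**
Reactants: 12 (4R,6R)-4-hydroxy-2,2,6-trimethylcyclohexanone (actinol)
Product: 13 (4R,6R)-4-(tert-butyldimethylsilyloxy)-2,2,6-trimethylcyclohexanone
Conditions: TBSCl, imidazole, DMF, rt
Reagents that add atoms: tert-butyldimethylsilyl chloride, CC(C)(C)[Si](C)(C)Cl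
Why: Standard silyl ether formation protects the bought carbinol centre (future C3), which sits γ to the carbonyl and cannot be eliminated.

**Step 9**
Reactants: 13 silyloxy ketone
Product: 14 tert-butyl(dimethyl){[(1R,5R)-3,3,5-trimethyl-4-methylidenecyclohexyl]oxy}silane
Conditions: MePPh3Br, KOtBu, toluene, 90 °C
Reagents that add atoms: methyltriphenylphosphonium bromide, [Br-].C[P+](c1ccccc1)(c1ccccc1)c1ccccc1
Why: Wittig methylenation under the hot alkoxide conditions used for hindered ketones installs C7, and any epimerisation at the CHMe centre is harmless because step 10 destroys it.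

**Step 10**
Reactants: 14 methylenecyclohexane; 15 3-(trimethylsilyl)propynal
Product: 16 1-[(4R)-4-(tert-butyldimethylsilyloxy)-2,6,6-trimethylcyclohex-1-en-1-yl]-4-(trimethylsilyl)but-3-yn-2-ol (C8 epimers)
Conditions: Me2AlCl (1.5 equiv), CH2Cl2, −78 → −20 °C
Reagents that add atoms: none
Why: In this Lewis acid promoted carbonyl-ene reaction of a 1,1-disubstituted alkene, C7 attacks the aldehyde carbon (C8) while the only allylic hydrogen (C5–H) is transferred, so the double bond can only become the tetrasubstituted C5=C6; the silyl cap blocks attack at the alkyne, and the uncontrolled C8 carbinol is erased in step 12.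

**Step 11**
Reactants: 16 silylated alkynol
Product: 17 1-[(4R)-4-(tert-butyldimethylsilyloxy)-2,6,6-trimethylcyclohex-1-en-1-yl]but-3-yn-2-ol (C8 epimers)
Conditions: K2CO3 (cat.), MeOH, 0 °C → rt
Reagents that add atoms: none
Why: Methanolysis cleaves the alkynyl C–Si bond selectively and leaves the O-TBS ether, and doing it at the alcohol stage avoids methanol addition to an ynone.

**Step 12**
Reactants: 17 terminal alkynol
Product: 18 1-[(4R)-4-(tert-butyldimethylsilyloxy)-2,6,6-trimethylcyclohex-1-en-1-yl]but-3-yn-2-one (C13 ynone)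
Conditions: Dess–Martin periodinane, CH2Cl2, 0 °C; used directly
Reagents that add atoms: none
Why: Dess–Martin oxidation is neutral and fast, so the doubly activated C7H2 is not enolised and C5=C6 stays out of conjugation.

**Step 13**
Reactants: 18 C13 ynone; 11 C27 heptaenal
Product: 21 bis-TBS α-methylene-β-hydroxy ketone with C19H2=C9 and C10–OH (C40 skeleton; C10 epimers), via aluminium allenolate 19 (not isolated), via aluminium aldolate 20 (not isolated)
Conditions: DIBAL-H (1.4 equiv)/HMPA (3 equiv), THF, 0 °C; 18 (1.5 equiv), 0 °C, 30 min; then 11 (1.0 equiv), 0 °C → rt; aqueous Rochelle salt at pH 7; 21 used without storage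
Reagents that add atoms: none
Why: DIBAL-H·HMPA delivers hydride 1,4 to the terminal alkyne carbon (future C19) of 18 and generates the aluminium allenolate 19, an α-acylvinyl anion whose C9 adds through a closed Al-bound transition state to the C10 aldehyde of 11, giving aldolate 20 and, after work-up, carbinol 21. The closest known reaction type is the hydroalumination/aldol sequence of α,β-acetylenic ketones (vinylalumination, a reductive Morita–Baylis–Hillman reaction). No ring is closed; the step joins the chain at C9–C10, completes the C40 skeleton from a C13 and a C27 piece, and leaves C19 as the exo-methylene handle for the ester. The only new stereocentre, C10, is not controlled and need not be, since step 14 turns it into an sp2 carbon of C9=C10. The step needs 1,4- over 1,2-reduction of 18 (secured by the HMPA-complexed hydride), 1,2- over conjugate addition to the heptaenal (secured by Al–O activation in the cyclic transition state), and C9 rather than C7 as nucleophile, which holds because the enolate is made regiospecifically by hydride addition and not by deprotonation, so C7H2 and the unconjugated C5=C6 bond stay untouched. DIBAL-H is kept in slight deficit to 18 so that no free hydride meets aldehyde 11.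

**Step 14**
Reactants: 21 MBH-type carbinol; 22 (E)-2-decenoic acid
Product: 24 3,3′-bis-O-TBS ether of the target ((9E); C11 cis to C19H2O and trans to C8=O), via oxyphosphonium decenoate 23 (not isolated)
Conditions: PPh3/DIAD betaine preformed in THF–toluene, −20 °C; then 22, then 21, −20 → 0 °C
Reagents that add atoms: none
Why: In the SN2′ Mitsunobu reaction known for MBH alcohols, decenoate adds to the electrophilic C19 methylene of the enone while Ph3P=O leaves from C10; the allylic-strain-minimised addition–elimination places C11 trans to the C8 acyl group, and the product (a primary ester on a fully conjugated octaenone) is also the thermodynamic sink of any ion-pair return.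

**Step 15**
Reactants: 24 bis-TBS ether
Product: 25 target CNP0332433.1, (3R,3′R,6′R)-siphonaxanthin 19-[(E)-2-decenoate]
Conditions: HF·pyridine, excess pyridine, THF, 0 °C → rt, dark
Reagents that add atoms: none
Why: Buffered, non-basic fluoride desilylation frees both hydroxyls and spares the SN2′-labile allylic ester, the enolisable C7H2 and the acid-sensitive allylic C3′–O bond; no stereocentre is touched.

**Compound list**
1 | (R)-α-ionone | CC(=O)/C=C/[C@H]1C(C)=CCCC1(C)C | starting material
2 | (3R,6R)-3-hydroxy-α-ionone | CC(=O)/C=C/[C@H]1C(C)=C[C@H](O)CC1(C)C | intermediate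
3 | (3R,6R)-3-TBSO-α-ionone | CC(=O)/C=C/[C@H]1C(C)=C[C@H](O[Si](C)(C)C(C)(C)C)CC1(C)C | intermediate
4 | vinyl carbinol (C9′ epimers) | C=CC(C)(O)/C=C/[C@H]1C(C)=C[C@H](O[Si](C)(C)C(C)(C)C)CC1(C)C | intermediate
5 | C15 phosphonium bromide | [Br-].c1ccccc1[P+](c1ccccc1)(c1ccccc1)C/C=C(C)/C=C/[C@H]1C(C)=C[C@H](O[Si](C)(C)C(C)(C)C)CC1(C)C | intermediate
6 | (2E,4E,6E)-2,7-dimethylocta-2,4,6-trienedial | O=C/C(C)=C/C=C/C=C(C)/C=O | starting material
7 | (2E,4E,6E,8E)-4,9-dimethyl-10-oxodeca-2,4,6,8-tetraenenitrile | N#C/C=C/C(C)=C/C=C/C=C(C)/C=O | intermediate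
8 | C15 ylide | c1ccccc1[P+](c1ccccc1)(c1ccccc1)[CH-]/C=C(C)/C=C/[C@H]1C(C)=C[C@H](O[Si](C)(C)C(C)(C)C)CC1(C)C | intermediate
9 | C27 heptaenenitrile | N#C/C=C/C(C)=C/C=C/C=C(C)/C=C/C=C(C)/C=C/[C@H]1C(C)=C[C@H](O[Si](C)(C)C(C)(C)C)CC1(C)C | intermediate
10 | N-(diisobutylaluminio) aldimine of 11 | CC(C)C[Al](CC(C)C)N=C/C=C/C(C)=C/C=C/C=C(C)/C=C/C=C(C)/C=C/[C@H]1C(C)=C[C@H](O[Si](C)(C)C(C)(C)C)CC1(C)C | intermediate
11 | C27 heptaenal | O=C/C=C/C(C)=C/C=C/C=C(C)/C=C/C=C(C)/C=C/[C@H]1C(C)=C[C@H](O[Si](C)(C)C(C)(C)C)CC1(C)C | intermediate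
12 | (4R,6R)-actinol | O=C1C(C)(C)C[C@H](O)C[C@H]1C | starting material
13 | (4R,6R)-4-TBSO-2,2,6-trimethylcyclohexanone | O=C1C(C)(C)C[C@H](O[Si](C)(C)C(C)(C)C)C[C@H]1C | intermediate
14 | (1R,5R)-methylenecyclohexane silyl ether | C=C1C(C)(C)C[C@H](O[Si](C)(C)C(C)(C)C)C[C@H]1C | intermediate
15 | 3-(trimethylsilyl)propynal | O=CC#C[Si](C)(C)C | starting material
16 | ene adduct (C8 epimers) | C[Si](C)(C)C#CC(O)CC1=C(C)C[C@@H](O[Si](C)(C)C(C)(C)C)CC1(C)C | intermediate
17 | terminal alkynol (C8 epimers) | C#CC(O)CC1=C(C)C[C@@H](O[Si](C)(C)C(C)(C)C)CC1(C)C | intermediate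
18 | C13 ynone | C#CC(=O)CC1=C(C)C[C@@H](O[Si](C)(C)C(C)(C)C)CC1(C)C | intermediate
19 | diisobutylaluminium allenolate | C=C=C(O[Al](CC(C)C)CC(C)C)CC1=C(C)C[C@@H](O[Si](C)(C)C(C)(C)C)CC1(C)C | intermediate
20 | diisobutylaluminium aldolate | C=C(C(O[Al](CC(C)C)CC(C)C)/C=C/C(C)=C/C=C/C=C(C)/C=C/C=C(C)/C=C/[C@H]1C(C)=C[C@H](O[Si](C)(C)C(C)(C)C)CC1(C)C)C(=O)CC1=C(C)C[C@@H](O[Si](C)(C)C(C)(C)C)CC1(C)C | intermediate
21 | MBH-type carbinol (C10 epimers) | C=C(C(O)/C=C/C(C)=C/C=C/C=C(C)/C=C/C=C(C)/C=C/[C@H]1C(C)=C[C@H](O[Si](C)(C)C(C)(C)C)CC1(C)C)C(=O)CC1=C(C)C[C@@H](O[Si](C)(C)C(C)(C)C)CC1(C)C | intermediate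
22 | (E)-2-decenoic acid | CCCCCCC/C=C/C(=O)O | starting material
23 | C10 oxyphosphonium decenoate | C=C(C(O[P+](c1ccccc1)(c1ccccc1)c1ccccc1)/C=C/C(C)=C/C=C/C=C(C)/C=C/C=C(C)/C=C/[C@H]1C(C)=C[C@H](O[Si](C)(C)C(C)(C)C)CC1(C)C)C(=O)CC1=C(C)C[C@@H](O[Si](C)(C)C(C)(C)C)CC1(C)C.CCCCCCC/C=C/C(=O)[O-] | intermediate
24 | 3,3′-bis-O-TBS target | CCCCCCC/C=C/C(=O)OC\C(=C/C=C/C(C)=C/C=C/C=C(C)/C=C/C=C(C)/C=C/[C@H]1C(C)=C[C@H](O[Si](C)(C)C(C)(C)C)CC1(C)C)C(=O)CC1=C(C)C[C@@H](O[Si](C)(C)C(C)(C)C)CC1(C)C | intermediate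
25 | CNP0332433.1 | CCCCCCC/C=C/C(=O)OC\C(=C/C=C/C(C)=C/C=C/C=C(C)/C=C/C=C(C)/C=C/[C@H]1C(C)=C[C@H](O)CC1(C)C)C(=O)CC1=C(C)C[C@@H](O)CC1(C)C | target

**Totals**
Total step count: 15. Longest linear sequence: 9 (steps 1, 2, 3, 4, 6, 7, 13, 14, 15).

**Steps most likely to fail**

1. **Step 13.** Addition to the vinylogously deactivated heptaenal may be so slow that the allenolate is consumed by proton transfer from C7H2 or by self-condensation.
 - Fallback: the C9–C10 aldol is moved to a short, much more electrophilic aldehyde, and the polyene is closed last at C11′=C12′.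
 - It sets out from 7. DIBAL-H (2.2 equiv, −78 °C, then wet silica) gives (2E,4E,6E,8E)-10-hydroxy-4,9-dimethyldeca-2,4,6,8-tetraenal F1.
 - MnO2 then gives (2E,4E,6E,8E)-2,7-dimethyldeca-2,4,6,8-tetraenedial F2.
 - Allenolate 19, made from 18 as before, adds to the unhindered C10 aldehyde of F2 rather than to the α-methyl-branched C12′ aldehyde. This gives the C25 carbinol aldehyde F3.
 - SN2′ Mitsunobu reaction with 22 gives the C25 keto ester aldehyde F4.
 - A base-free Wittig reaction of F4 with salt 5 in refluxing 1,2-epoxybutane (HBr scavenger) comes back to the route at 24.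

2. **Step 14.** The oxyphosphonium ion may ionise to a delocalised polyenyl cation. Carboxylate capture at remote chain positions or proton loss would follow.
 - Fallback: acylation and transposition are separated.
 - It sets out from 21. Steglich esterification with 22 (DIC, cat. DMAP, CH2Cl2, −20 °C) gives the secondary C10 (E)-2-decenoate F5.
 - A nucleophile-catalysed 1,3-acyloxy shift (DABCO cat., THF, rt; SN2′ ammonium salt formation followed by carboxylate return at C19) isomerises F5 to the conjugated primary ester and comes back at 24.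

3. **Step 10.** Cationic side reactions may outrun the ene pathway. These are a methyl shift next to the quaternary carbon, isomerisation of the exocyclic alkene, and attack at the alkyne.
 - Fallback: C6–C7 is made by cross-coupling instead.
 - It sets out from 13. KHMDS/PhNTf2 gives (4R)-4-(tert-butyldimethylsilyloxy)-2,6,6-trimethylcyclohex-1-en-1-yl triflate F6.
 - Stille coupling with allyltributylstannane (Pd(PPh3)4, LiCl, THF, reflux) gives the skipped diene F7.
 - Lemieux–Johnson cleavage of the monosubstituted alkene (OsO4 cat., NaIO4, 2,6-lutidine) gives [(4R)-4-(tert-butyldimethylsilyloxy)-2,6,6-trimethylcyclohex-1-en-1-yl]acetaldehyde F8.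
 - Ethynylmagnesium bromide (THF, −78 °C) comes back to the route at 17.

**Further compounds**
F1 | step 13 | (2E,4E,6E,8E)-10-hydroxy-4,9-dimethyldeca-2,4,6,8-tetraenal | O=C/C=C/C(C)=C/C=C/C=C(C)/CO
F2 | step 13 | (2E,4E,6E,8E)-2,7-dimethyldeca-2,4,6,8-tetraenedial | O=C/C=C/C(C)=C/C=C/C=C(C)/C=O
F3 | step 13 | C25 carbinol aldehyde (C10 epimers) | C=C(C(O)/C=C/C(C)=C/C=C/C=C(C)/C=O)C(=O)CC1=C(C)C[C@@H](O[Si](C)(C)C(C)(C)C)CC1(C)C
F4 | step 13 | C25 keto ester aldehyde (9E) | CCCCCCC/C=C/C(=O)OC\C(=C/C=C/C(C)=C/C=C/C=C(C)/C=O)C(=O)CC1=C(C)C[C@@H](O[Si](C)(C)C(C)(C)C)CC1(C)C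
F5 | step 14 | secondary C10 (E)-2-decenoate of 21 (C10 epimers) | C=C(C(OC(=O)/C=C/CCCCCCC)/C=C/C(C)=C/C=C/C=C(C)/C=C/C=C(C)/C=C/[C@H]1C(C)=C[C@H](O[Si](C)(C)C(C)(C)C)CC1(C)C)C(=O)CC1=C(C)C[C@@H](O[Si](C)(C)C(C)(C)C)CC1(C)C
F6 | step 10 | (4R)-4-(tert-butyldimethylsilyloxy)-2,6,6-trimethylcyclohex-1-en-1-yl triflate | O=S(=O)(OC1=C(C)C[C@@H](O[Si](C)(C)C(C)(C)C)CC1(C)C)C(F)(F)F
F7 | step 10 | tert-butyl(dimethyl){[(1R)-3,5,5-trimethyl-4-(prop-2-en-1-yl)cyclohex-3-en-1-yl]oxy}silane | C=CCC1=C(C)C[C@@H](O[Si](C)(C)C(C)(C)C)CC1(C)C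
F8 | step 10 | [(4R)-4-(tert-butyldimethylsilyloxy)-2,6,6-trimethylcyclohex-1-en-1-yl]acetaldehyde | O=CCC1=C(C)C[C@@H](O[Si](C)(C)C(C)(C)C)CC1(C)C
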